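**The decision.** I count time in lifetimes of left-handed substrate and ask how far a second clock, one that ignores free catalyst, has run by the moment of looking. The amber run is this very flask, followed so far.

- amber: left-handed substrate 0.80 M; right-handed substrate 0.80 M; partner 1.2 M; free catalyst 8 mM; the very flask that is asked about, followed so far
- flask: left-handed substrate 0.80 M; partner 1.20 M; free catalyst 8.0 mM; right-handed substrate 0.80 M

amber run (percent of the left-handed substrate and right-handed substrate together charged)

| time / s | left-handed product / % | left-handed substrate / % |
|---|---|---|
| 20.0 | 13.5 | 35.6 |
| 40.0 | 22.9 | 28.1 |
| 50.0 | 25.9 | 26.4 |
| 80.0 | 31.6 | 19.8 |
| 90.0 | 33.4 | 18.4 |
| 120 | 35.9 | 15.3 |

(standard deviation of a reading: 1 percentage point)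

1. apparent order in partner when 30 % of the left-handed substrate and right-handed substrate together are converted (percent change of the rate of making left-handed product for one percent more partner charged)
2. apparent order in free catalyst when 30 % of the left-handed substrate and right-handed substrate together are converted (percent change of the rate of making left-handed product for one percent more free catalyst charged)
3. factor on the rate of making left-handed product when 30 % of the left-handed substrate and right-handed substrate together are converted if free catalyst is charged twice over

- free catalyst is single-handed; left-handed substrate and right-handed substrate are mirror images of each other, charged as a racemate, each of them at the stated concentration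
- what was read earlier has a scatter of 1 percentage point, one standard deviation
- no earlier run changes the charge of free catalyst; that part of a forecast is a guess
- no earlier run changes the charge of partner; that part of a forecast is a guess

**The lifetime.** Half of the charge is left-handed substrate, so the first amber reading gives 58.9 s, the early pseudo-first-order lifetime of left-handed substrate. Between the last two amber readings that lifetime reads 2.76 times longer. If partner goes one for one with left-handed substrate, its charge over what stands at the last reading is 1.86, which is less than the stretch.

**Two extremes.** Without a second clock, free catalyst merely rescales time, so the composition at 30 % is unchanged and I get order 1 and factor 2. With a second clock much faster than the lifetime, more catalyst outruns the loss, and the order climbs far above 1. The amber stretch beyond that partner ratio is a hint of a second clock and no measure of it: it rests on the readings 18.4 % and 15.3 %, each with a scatter of 1 percentage point, and right-handed substrate, which no amber column shows, may take partner as well. My reckoning is therefore a flask between the extremes, with order 1 or somewhat above in free catalyst and factor 2 or somewhat above. For partner, 0.720 M left at that conversion gives a floor of 1.67, which a second clock raises.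

**The forecast.** It says 2.2 in partner, 0.95 in free catalyst and factor 1.9, on the ground "I assume near first order"; my lower end of 1 for the catalyst order is higher than its figure.

**The result.** The flask gives 2.0 in partner, 1.2 in free catalyst and factor 2.18, with 30 % reached at 0.909 min.

    partner + free catalyst + left-handed substrate → free catalyst + left-handed product (k = 120 M⁻² min⁻¹)
    partner + free catalyst + right-handed substrate → free catalyst + right-handed product (k = 13.0 M⁻² min⁻¹)
    partner → decomposed reagent (k = 0.140 min⁻¹)
    free catalyst → spent catalyst (k = 1.50 × 10⁻⁵ min⁻¹)

At the start, the reaction with left-handed substrate uses partner 5.5 times as fast as decomposition does. One carried lifetime of 58.9 s is 0.137 of the lifetime of partner against decomposition, 7.14 min.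

The data were computed on assumed constants; the scatter is artificial.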